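## Retrosynthetic overview

1. The last stereocentre, flavanone C2, is set by ligand-controlled conjugate phenylation of a chromone. The chromone ring is built on the C4-aryl ring (primed locants, C1' on flavan C4) by ortho-formylation at C5', conversion to an ynone and 6-endo closure by O4'.
2. The strategy rests on one feature: flavan C2 is a benzylic ether carbon lying 1,3 to the diaryl methine C4 and bonded to O1 on C8a. The pyran ring C of the flavan is therefore opened at O1–C2 to a C8a phenol and a (1R)-benzylic alcohol, and is closed again with inversion.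
3. The open chain is cut from a flat 4-arylcoumarin. C4 comes from asymmetric conjugate reduction; the lactone is then opened to a Weinreb amide, converted to the phenyl ketone and reduced asymmetrically.
4. The coumarin comes from an aryl 3-arylpropiolate by gold-catalysed hydroarylation. The acid is made from 2,4-dihydroxy-6-methoxybenzaldehyde and the phenol from 2,5-dimethoxyresorcinol.
5. Ring order: coumarin lactone (temporary), flavan pyran ring C, chromone ring, flavanone (by arylation at C2).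

Key step: step 12

Remark (protecting groups): TIPS = triisopropylsilyl, Bn = benzyl, chroman = 3,4-dihydro-2H-chromene; O4' and flavan O7 are carried as TIPS ethers and O6' as a benzyl ether, so that no acid is needed once the electron-rich, acid-labile diaryl methine C4 exists.

Remark (assumption): the sense of induction in steps 8 and 19 is assigned by analogy with simpler 4-arylcoumarins and chromones; if a first correlation shows the opposite sense, the antipodal ligand is used and nothing else changes.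

Remark (descriptors): the diaryl methine carbon is S in the ring-closed compounds and R in the open-chain phenols 12, 14 and 15 only because the priority order of the two aryl groups changes; its configuration is the same throughout.

## Route

Step 1
Reactants: 1 2,4-dihydroxy-6-methoxybenzaldehyde
Product: 2 2-hydroxy-6-methoxy-4-(triisopropylsilyloxy)benzaldehyde
Conditions: TIPSCl (1.05 equiv), imidazole, CH2Cl2, 0 °C
Reagents that add atoms: chlorotriisopropylsilane, CC(C)[Si](Cl)(C(C)C)C(C)C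
Why: Selective silyl ether formation at the more acidic para hydroxyl, the ortho hydroxyl being held in a hydrogen bond to the formyl group.

Step 2
Reactants: 2 2-hydroxy-6-methoxy-4-(triisopropylsilyloxy)benzaldehyde
Product: 3 2-(benzyloxy)-6-methoxy-4-(triisopropylsilyloxy)benzaldehyde
Conditions: BnOH, PPh3, DIAD, THF, 0 °C to rt
Reagents that add atoms: benzyl alcohol, OCc1ccccc1
Why: Mitsunobu O-alkylation of the chelated phenol under neutral conditions, which spares the base-sensitive para-formyl aryl silyl ether.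

Step 3
Reactants: 3 2-(benzyloxy)-6-methoxy-4-(triisopropylsilyloxy)benzaldehyde
Product: 4 1-(benzyloxy)-2-(2,2-dibromoethenyl)-3-methoxy-5-(triisopropylsilyloxy)benzene
Conditions: CBr4, PPh3, Zn dust, CH2Cl2, rt
Reagents that add atoms: carbon tetrabromide, BrC(Br)(Br)Br
Why: Corey–Fuchs dibromo-olefination (Wittig-type reaction of Ph3P=CBr2), with zinc keeping the medium free of HBr.

Step 4
Reactants: 4 1-(benzyloxy)-2-(2,2-dibromoethenyl)-3-methoxy-5-(triisopropylsilyloxy)benzene
Product: 6 3-[2-(benzyloxy)-6-methoxy-4-(triisopropylsilyloxy)phenyl]prop-2-ynoic acid, via lithium arylacetylide 5 (not isolated)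
Conditions: n-BuLi (2.1 equiv), THF, −78 °C; CO2, −78 °C to 0 °C; cold 1 M HCl to pH 3
Reagents that add atoms: carbon dioxide, O=C=O
Why: Second stage of the Corey–Fuchs sequence (bromine–lithium exchange and rearrangement to the lithium acetylide) followed by carboxylation of the acetylide.

Step 5
Reactants: 7 2,5-dimethoxyresorcinol (2,5-dimethoxybenzene-1,3-diol)
Product: 8 2,5-dimethoxy-3-(triisopropylsilyloxy)phenol
Conditions: TIPSCl (1.0 equiv), imidazole, DMF, 0 °C to rt
Reagents that add atoms: chlorotriisopropylsilane, CC(C)[Si](Cl)(C(C)C)C(C)C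
Why: Monosilylation of a symmetrical diol, in which only one monoether is possible and the bis-ether and unreacted diol should be separable and recyclable.

Step 6
Reactants: 6 3-[2-(benzyloxy)-6-methoxy-4-(triisopropylsilyloxy)phenyl]prop-2-ynoic acid; 8 2,5-dimethoxy-3-(triisopropylsilyloxy)phenol
Product: 9 2,5-dimethoxy-3-(triisopropylsilyloxy)phenyl 3-[2-(benzyloxy)-6-methoxy-4-(triisopropylsilyloxy)phenyl]prop-2-ynoate
Conditions: DCC, DMAP (cat.), CH2Cl2, 0 °C to rt
Reagents that add atoms: none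
Why: Steglich esterification; the two ortho substituents of the arylpropiolic acid block the dehydro-Diels–Alder dimerisation that such acids otherwise undergo on activation.

Step 7
Reactants: 9 2,5-dimethoxy-3-(triisopropylsilyloxy)phenyl 3-[2-(benzyloxy)-6-methoxy-4-(triisopropylsilyloxy)phenyl]prop-2-ynoate
Product: 10 4-[2-(benzyloxy)-6-methoxy-4-(triisopropylsilyloxy)phenyl]-5,8-dimethoxy-7-(triisopropylsilyloxy)-2H-chromen-2-one
Conditions: (Ph3P)AuCl (5 mol %), AgOTf (5 mol %), ClCH2CH2Cl, 25 to 60 °C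
Reagents that add atoms: none
Why: Monovalent gold-catalysed intramolecular hydroarylation of an aryl alkynoate, in which the only free ortho carbon of the phenol ester (para to the silyloxy group, ortho to a methoxy group) attacks the aryl-bearing alkyne carbon in a 6-endo-dig Friedel–Crafts-type closure.

Step 8
Reactants: 10 4-[2-(benzyloxy)-6-methoxy-4-(triisopropylsilyloxy)phenyl]-5,8-dimethoxy-7-(triisopropylsilyloxy)-2H-chromen-2-one
Product: 11 (4S)-4-[2-(benzyloxy)-6-methoxy-4-(triisopropylsilyloxy)phenyl]-5,8-dimethoxy-7-(triisopropylsilyloxy)chroman-2-one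
Conditions: Cu(OAc)2·H2O (5 mol %), (S)-DTBM-SEGPHOS (5.5 mol %), (EtO)2MeSiH (1.5 equiv), t-BuOH (1.5 equiv), toluene, 0 °C to rt
Reagents that add atoms: none
Why: Copper hydride-catalysed asymmetric conjugate reduction of a 4-arylcoumarin, in which the ligand-bound Cu–H delivers hydride to one face of the flat C4 (catalyst control, giving 4S) and t-BuOH protonates the copper enolate before it can fragment or be reduced further.

Step 9
Reactants: 11 (4S)-4-[2-(benzyloxy)-6-methoxy-4-(triisopropylsilyloxy)phenyl]-5,8-dimethoxy-7-(triisopropylsilyloxy)chroman-2-one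
Product: 12 (3R)-3-[2-(benzyloxy)-6-methoxy-4-(triisopropylsilyloxy)phenyl]-3-[2-hydroxy-3,6-dimethoxy-4-(triisopropylsilyloxy)phenyl]-N-methoxy-N-methylpropanamide
Conditions: MeNH(OMe)·HCl, i-PrMgCl, THF, −20 to 0 °C
Reagents that add atoms: N,O-dimethylhydroxylamine hydrochloride, CNOC.Cl
Why: Aminolysis of the activated aryl ester (lactone opening) by the magnesium amide to give the Weinreb amide and the free C8a phenol; the stereocentre is β to the carbonyl and cannot epimerise.

Step 10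
Reactants: 12 (3R)-3-[2-(benzyloxy)-6-methoxy-4-(triisopropylsilyloxy)phenyl]-3-[2-hydroxy-3,6-dimethoxy-4-(triisopropylsilyloxy)phenyl]-N-methoxy-N-methylpropanamide; 13 phenylmagnesium bromide
Product: 14 (3R)-3-[2-(benzyloxy)-6-methoxy-4-(triisopropylsilyloxy)phenyl]-3-[2-hydroxy-3,6-dimethoxy-4-(triisopropylsilyloxy)phenyl]-1-phenylpropan-1-one
Conditions: PhMgBr (3.5 equiv), THF, 0 °C to rt; aq. NH4Cl
Reagents that add atoms: none
Why: Weinreb ketone synthesis, in which the first equivalent deprotonates the phenol and the chelated tetrahedral intermediate prevents over-addition.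

Step 11
Reactants: 14 (3R)-3-[2-(benzyloxy)-6-methoxy-4-(triisopropylsilyloxy)phenyl]-3-[2-hydroxy-3,6-dimethoxy-4-(triisopropylsilyloxy)phenyl]-1-phenylpropan-1-one
Product: 15 (1R,3R)-3-[2-(benzyloxy)-6-methoxy-4-(triisopropylsilyloxy)phenyl]-3-[2-hydroxy-3,6-dimethoxy-4-(triisopropylsilyloxy)phenyl]-1-phenylpropan-1-ol
Conditions: RuCl[(R,R)-TsDPEN](p-cymene) (2 mol %), HCO2H–Et3N (5:2), CH2Cl2, 30 °C
Reagents that add atoms: none
Why: Asymmetric transfer hydrogenation of an aryl alkyl ketone, in which the (R,R)-catalyst gives the (1R)-carbinol under reagent control regardless of the remote C3 centre; unlike a borane reduction it tolerates the free phenol.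

Step 12
Reactants: 15 (1R,3R)-3-[2-(benzyloxy)-6-methoxy-4-(triisopropylsilyloxy)phenyl]-3-[2-hydroxy-3,6-dimethoxy-4-(triisopropylsilyloxy)phenyl]-1-phenylpropan-1-ol
Product: 16 (2S,4S)-4-[2-(benzyloxy)-6-methoxy-4-(triisopropylsilyloxy)phenyl]-5,8-dimethoxy-2-phenyl-7-(triisopropylsilyloxy)chroman
Conditions: PPh3 (1.5 equiv), DIAD (1.5 equiv), toluene (0.02 M), 0 °C to rt
Reagents that add atoms: none
Why: PPh3 and DIAD form a betaine that deprotonates the phenol and turns the (1R)-carbinol into its alkoxyphosphonium ion, and the C8a phenoxide then displaces Ph3P=O from the rear of the benzylic carbon (SN2). The closest known reaction type is the intramolecular Mitsunobu etherification of 3-(2-hydroxyaryl)-1-arylpropan-1-ols to 2-arylchromans, which proceeds with inversion. The pyran ring C of the flavan closes in 6-exo-tet mode by forming O1–C2. C2 becomes S by inversion of the carbinol set in step 11 and C4 (set in step 8) is untouched, so the 2,4-trans relationship follows from two reagent-controlled steps and not from any conformational preference of the ring. The step needs substitution to win over E2 elimination and over ionisation of the benzylic centre, and it needs a single nucleophile: the unactivated phenyl group, the non-polar solvent and the six-membered transition state should secure the former, and the benzyl cap on O6' (with O4' and O7 silylated) secures the latter.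

Step 13
Reactants: 16 (2S,4S)-4-[2-(benzyloxy)-6-methoxy-4-(triisopropylsilyloxy)phenyl]-5,8-dimethoxy-2-phenyl-7-(triisopropylsilyloxy)chroman
Product: 17 2-[(2S,4S)-5,8-dimethoxy-2-phenyl-7-(triisopropylsilyloxy)chroman-4-yl]-3-methoxy-5-(triisopropylsilyloxy)phenol
Conditions: H2 (1 atm), Pd/C, EtOAc, rt
Reagents that add atoms: none
Why: Hydrogenolysis of the only benzyl ether under neutral conditions frees the one phenol (O6'-H) that has a single open ortho carbon, while aryl silyl ethers and the cyclic benzylic ether should not be cleaved.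

Step 14
Reactants: 17 2-[(2S,4S)-5,8-dimethoxy-2-phenyl-7-(triisopropylsilyloxy)chroman-4-yl]-3-methoxy-5-(triisopropylsilyloxy)phenol
Product: 18 3-[(2S,4S)-5,8-dimethoxy-2-phenyl-7-(triisopropylsilyloxy)chroman-4-yl]-2-hydroxy-4-methoxy-6-(triisopropylsilyloxy)benzaldehyde
Conditions: MgCl2, Et3N, paraformaldehyde, MeCN, reflux
Reagents that add atoms: paraformaldehyde (formaldehyde), C=O
Why: Magnesium phenoxide-directed ortho-formylation (Casnati–Skattebøl reaction), in which formaldehyde is delivered inside the magnesium chelate to the only free ortho carbon (C5') and a second formaldehyde accepts hydride; C3' and flavan C6, which an intermolecular Friedel–Crafts acylation would also attack, are left alone.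

Step 15
Reactants: 18 3-[(2S,4S)-5,8-dimethoxy-2-phenyl-7-(triisopropylsilyloxy)chroman-4-yl]-2-hydroxy-4-methoxy-6-(triisopropylsilyloxy)benzaldehyde
Product: 19 2-(benzyloxy)-3-[(2S,4S)-5,8-dimethoxy-2-phenyl-7-(triisopropylsilyloxy)chroman-4-yl]-4-methoxy-6-(triisopropylsilyloxy)benzaldehyde
Conditions: BnBr, K2CO3, acetone, 50 °C
Reagents that add atoms: benzyl bromide, BrCc1ccccc1
Why: Williamson etherification of the chelated phenol, which caps O6' so that only O4' can later close the pyranone ring; the robust TIPS ethers should survive carbonate in an aprotic solvent.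

Step 16
Reactants: 19 2-(benzyloxy)-3-[(2S,4S)-5,8-dimethoxy-2-phenyl-7-(triisopropylsilyloxy)chroman-4-yl]-4-methoxy-6-(triisopropylsilyloxy)benzaldehyde; 20 ethynylmagnesium bromide
Product: 21 1-{2-(benzyloxy)-3-[(2S,4S)-5,8-dimethoxy-2-phenyl-7-(triisopropylsilyloxy)chroman-4-yl]-4-methoxy-6-(triisopropylsilyloxy)phenyl}prop-2-yn-1-ol (both carbinol epimers)
Conditions: HC≡CMgBr (3 equiv), THF, 0 °C; aq. NH4Cl
Reagents that add atoms: none
Why: Grignard addition of a small nucleophile to the hindered aldehyde; the new carbinol centre is removed by oxidation in the next step, so its configuration does not matter.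

Step 17
Reactants: 21 1-{2-(benzyloxy)-3-[(2S,4S)-5,8-dimethoxy-2-phenyl-7-(triisopropylsilyloxy)chroman-4-yl]-4-methoxy-6-(triisopropylsilyloxy)phenyl}prop-2-yn-1-ol
Product: 22 1-{2-(benzyloxy)-3-[(2S,4S)-5,8-dimethoxy-2-phenyl-7-(triisopropylsilyloxy)chroman-4-yl]-4-methoxy-6-(triisopropylsilyloxy)phenyl}prop-2-yn-1-one
Conditions: Dess–Martin periodinane, NaHCO3, CH2Cl2, 0 °C
Reagents that add atoms: none
Why: Dess–Martin oxidation of the propargylic benzylic alcohol to the ynone under buffered, near-neutral conditions.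

Step 18
Reactants: 22 1-{2-(benzyloxy)-3-[(2S,4S)-5,8-dimethoxy-2-phenyl-7-(triisopropylsilyloxy)chroman-4-yl]-4-methoxy-6-(triisopropylsilyloxy)phenyl}prop-2-yn-1-one
Product: 24 5-(benzyloxy)-6-[(2S,4S)-7-hydroxy-5,8-dimethoxy-2-phenylchroman-4-yl]-7-methoxy-4H-chromen-4-one, via bis-phenol ynone 23 (not isolated)
Conditions: TBAF (2.5 equiv), THF, −20 to 0 °C; aq. NH4Cl
Reagents that add atoms: none
Why: Fluoride cleaves both aryl silyl ethers, and the phenoxide ortho to the carbonyl (O4') adds to the ynone terminus in a 6-endo-dig oxa-Michael addition to close the chromone ring; O6' is benzylated, so only the 6-substituted regioisomer can form.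

Step 19
Reactants: 24 5-(benzyloxy)-6-[(2S,4S)-7-hydroxy-5,8-dimethoxy-2-phenylchroman-4-yl]-7-methoxy-4H-chromen-4-one; 25 phenylboronic acid
Product: 26 (2R)-5-(benzyloxy)-6-[(2S,4S)-7-hydroxy-5,8-dimethoxy-2-phenylchroman-4-yl]-7-methoxy-2-phenylchroman-4-one
Conditions: [Rh(OH)(cod)]2 (2.5 mol %), (R)-2,2'-bis[bis(3,4,5-trifluorophenyl)phosphino]-6,6'-dimethoxy-1,1'-biphenyl (5.5 mol %), PhB(OH)2 (3 equiv), toluene–H2O, 25 °C
Reagents that add atoms: none
Why: Rhodium-catalysed asymmetric 1,4-addition of an arylboronic acid to a chromone (Hayashi–Miyaura reaction), in which the phenylrhodium species adds across C2=C3 on the face chosen by the ligand (catalyst control, giving 2R) and water protonates the rhodium enolate.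

Step 20
Reactants: 26 (2R)-5-(benzyloxy)-6-[(2S,4S)-7-hydroxy-5,8-dimethoxy-2-phenylchroman-4-yl]-7-methoxy-2-phenylchroman-4-one
Product: 27 (2R)-5-hydroxy-6-[(2S,4S)-7-hydroxy-5,8-dimethoxy-2-phenylchroman-4-yl]-7-methoxy-2-phenylchroman-4-one
Conditions: H2 (1 atm), Pd/C, EtOAc–MeOH, rt
Reagents that add atoms: none
Why: Hydrogenolysis of the last benzyl ether under neutral conditions gives the chelated 5-hydroxyl without touching the base- and acid-sensitive flavanone C2 or the diaryl methine; the carbonyl and the ring benzylic ethers should survive a short exposure at atmospheric pressure.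

## Compound list

1 | 2,4-dihydroxy-6-methoxybenzaldehyde | COc1cc(O)cc(O)c1C=O | starting material
2 | 2-hydroxy-6-methoxy-4-(triisopropylsilyloxy)benzaldehyde | COc1cc(O[Si](C(C)C)(C(C)C)C(C)C)cc(O)c1C=O | intermediate
3 | 2-(benzyloxy)-6-methoxy-4-(triisopropylsilyloxy)benzaldehyde | COc1cc(O[Si](C(C)C)(C(C)C)C(C)C)cc(OCc2ccccc2)c1C=O | intermediate
4 | 1-(benzyloxy)-2-(2,2-dibromoethenyl)-3-methoxy-5-(triisopropylsilyloxy)benzene | COc1cc(O[Si](C(C)C)(C(C)C)C(C)C)cc(OCc2ccccc2)c1C=C(Br)Br | intermediate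
5 | lithium [2-(benzyloxy)-6-methoxy-4-(triisopropylsilyloxy)phenyl]acetylide | COc1cc(O[Si](C(C)C)(C(C)C)C(C)C)cc(OCc2ccccc2)c1C#C[Li] | intermediate (not isolated)
6 | 3-[2-(benzyloxy)-6-methoxy-4-(triisopropylsilyloxy)phenyl]prop-2-ynoic acid | COc1cc(O[Si](C(C)C)(C(C)C)C(C)C)cc(OCc2ccccc2)c1C#CC(=O)O | intermediate
7 | 2,5-dimethoxyresorcinol | COc1cc(O)c(OC)c(O)c1 | starting material
8 | 2,5-dimethoxy-3-(triisopropylsilyloxy)phenol | COc1cc(O)c(OC)c(O[Si](C(C)C)(C(C)C)C(C)C)c1 | intermediate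
9 | 2,5-dimethoxy-3-(triisopropylsilyloxy)phenyl 3-[2-(benzyloxy)-6-methoxy-4-(triisopropylsilyloxy)phenyl]prop-2-ynoate | COc1cc(OC(=O)C#Cc2c(OC)cc(O[Si](C(C)C)(C(C)C)C(C)C)cc2OCc2ccccc2)c(OC)c(O[Si](C(C)C)(C(C)C)C(C)C)c1 | intermediate
10 | 4-[2-(benzyloxy)-6-methoxy-4-(triisopropylsilyloxy)phenyl]-5,8-dimethoxy-7-(triisopropylsilyloxy)-2H-chromen-2-one | COc1cc(O[Si](C(C)C)(C(C)C)C(C)C)cc(OCc2ccccc2)c1C1=CC(=O)Oc2c(OC)c(O[Si](C(C)C)(C(C)C)C(C)C)cc(OC)c21 | intermediate
11 | (4S)-4-[2-(benzyloxy)-6-methoxy-4-(triisopropylsilyloxy)phenyl]-5,8-dimethoxy-7-(triisopropylsilyloxy)chroman-2-one | COc1cc(O[Si](C(C)C)(C(C)C)C(C)C)cc(OCc2ccccc2)c1[C@@H]1CC(=O)Oc2c(OC)c(O[Si](C(C)C)(C(C)C)C(C)C)cc(OC)c21 | intermediate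
12 | (3R)-3-[2-(benzyloxy)-6-methoxy-4-(triisopropylsilyloxy)phenyl]-3-[2-hydroxy-3,6-dimethoxy-4-(triisopropylsilyloxy)phenyl]-N-methoxy-N-methylpropanamide | COc1cc(O[Si](C(C)C)(C(C)C)C(C)C)cc(OCc2ccccc2)c1[C@@H](c1c(OC)cc(O[Si](C(C)C)(C(C)C)C(C)C)c(OC)c1O)CC(=O)N(C)OC | intermediate
13 | phenylmagnesium bromide | Br[Mg]c1ccccc1 | starting material
14 | (3R)-3-[2-(benzyloxy)-6-methoxy-4-(triisopropylsilyloxy)phenyl]-3-[2-hydroxy-3,6-dimethoxy-4-(triisopropylsilyloxy)phenyl]-1-phenylpropan-1-one | COc1cc(O[Si](C(C)C)(C(C)C)C(C)C)cc(OCc2ccccc2)c1[C@@H](c1c(OC)cc(O[Si](C(C)C)(C(C)C)C(C)C)c(OC)c1O)CC(=O)c1ccccc1 | intermediate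
15 | (1R,3R)-3-[2-(benzyloxy)-6-methoxy-4-(triisopropylsilyloxy)phenyl]-3-[2-hydroxy-3,6-dimethoxy-4-(triisopropylsilyloxy)phenyl]-1-phenylpropan-1-ol | COc1cc(O[Si](C(C)C)(C(C)C)C(C)C)cc(OCc2ccccc2)c1[C@@H](c1c(OC)cc(O[Si](C(C)C)(C(C)C)C(C)C)c(OC)c1O)C[C@@H](O)c1ccccc1 | intermediate
16 | (2S,4S)-4-[2-(benzyloxy)-6-methoxy-4-(triisopropylsilyloxy)phenyl]-5,8-dimethoxy-2-phenyl-7-(triisopropylsilyloxy)chroman | COc1cc(O[Si](C(C)C)(C(C)C)C(C)C)cc(OCc2ccccc2)c1[C@@H]1C[C@@H](c2ccccc2)Oc2c(OC)c(O[Si](C(C)C)(C(C)C)C(C)C)cc(OC)c21 | intermediate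
17 | 2-[(2S,4S)-5,8-dimethoxy-2-phenyl-7-(triisopropylsilyloxy)chroman-4-yl]-3-methoxy-5-(triisopropylsilyloxy)phenol | COc1cc(O[Si](C(C)C)(C(C)C)C(C)C)cc(O)c1[C@@H]1C[C@@H](c2ccccc2)Oc2c(OC)c(O[Si](C(C)C)(C(C)C)C(C)C)cc(OC)c21 | intermediate
18 | 3-[(2S,4S)-5,8-dimethoxy-2-phenyl-7-(triisopropylsilyloxy)chroman-4-yl]-2-hydroxy-4-methoxy-6-(triisopropylsilyloxy)benzaldehyde | COc1cc(O[Si](C(C)C)(C(C)C)C(C)C)c(C=O)c(O)c1[C@@H]1C[C@@H](c2ccccc2)Oc2c(OC)c(O[Si](C(C)C)(C(C)C)C(C)C)cc(OC)c21 | intermediate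
19 | 2-(benzyloxy)-3-[(2S,4S)-5,8-dimethoxy-2-phenyl-7-(triisopropylsilyloxy)chroman-4-yl]-4-methoxy-6-(triisopropylsilyloxy)benzaldehyde | COc1cc(O[Si](C(C)C)(C(C)C)C(C)C)c(C=O)c(OCc2ccccc2)c1[C@@H]1C[C@@H](c2ccccc2)Oc2c(OC)c(O[Si](C(C)C)(C(C)C)C(C)C)cc(OC)c21 | intermediate
20 | ethynylmagnesium bromide | C#C[Mg]Br | starting material
21 | 1-{2-(benzyloxy)-3-[(2S,4S)-5,8-dimethoxy-2-phenyl-7-(triisopropylsilyloxy)chroman-4-yl]-4-methoxy-6-(triisopropylsilyloxy)phenyl}prop-2-yn-1-ol (both carbinol epimers) | COc1cc(O[Si](C(C)C)(C(C)C)C(C)C)c(C(O)C#C)c(OCc2ccccc2)c1[C@@H]1C[C@@H](c2ccccc2)Oc2c(OC)c(O[Si](C(C)C)(C(C)C)C(C)C)cc(OC)c21 | intermediate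
22 | 1-{2-(benzyloxy)-3-[(2S,4S)-5,8-dimethoxy-2-phenyl-7-(triisopropylsilyloxy)chroman-4-yl]-4-methoxy-6-(triisopropylsilyloxy)phenyl}prop-2-yn-1-one | COc1cc(O[Si](C(C)C)(C(C)C)C(C)C)c(C(=O)C#C)c(OCc2ccccc2)c1[C@@H]1C[C@@H](c2ccccc2)Oc2c(OC)c(O[Si](C(C)C)(C(C)C)C(C)C)cc(OC)c21 | intermediate
23 | 1-{2-(benzyloxy)-6-hydroxy-3-[(2S,4S)-7-hydroxy-5,8-dimethoxy-2-phenylchroman-4-yl]-4-methoxyphenyl}prop-2-yn-1-one | COc1cc(O)c(C(=O)C#C)c(OCc2ccccc2)c1[C@@H]1C[C@@H](c2ccccc2)Oc2c(OC)c(O)cc(OC)c21 | intermediate (not isolated)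
24 | 5-(benzyloxy)-6-[(2S,4S)-7-hydroxy-5,8-dimethoxy-2-phenylchroman-4-yl]-7-methoxy-4H-chromen-4-one | COc1cc2OC=CC(=O)c2c(OCc3ccccc3)c1[C@@H]1C[C@@H](c3ccccc3)Oc3c(OC)c(O)cc(OC)c31 | intermediate
25 | phenylboronic acid | OB(O)c1ccccc1 | starting material
26 | (2R)-5-(benzyloxy)-6-[(2S,4S)-7-hydroxy-5,8-dimethoxy-2-phenylchroman-4-yl]-7-methoxy-2-phenylchroman-4-one | COc1cc2O[C@@H](c3ccccc3)CC(=O)c2c(OCc3ccccc3)c1[C@@H]1C[C@@H](c3ccccc3)Oc3c(OC)c(O)cc(OC)c31 | intermediate
27 | (2R)-5-hydroxy-6-[(2S,4S)-7-hydroxy-5,8-dimethoxy-2-phenylchroman-4-yl]-7-methoxy-2-phenylchroman-4-one (CNP0301559.1) | COc1cc2c(c(O)c1[C@@H]1C[C@@H](c3ccccc3)Oc3c(OC)c(O)cc(OC)c31)C(=O)C[C@H](c1ccccc1)O2 | target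

## Step count and risk

Total step count: 20. Longest linear sequence: 19 steps (steps 1–4 and 6–20, from aldehyde 1); step 5 is the one-step side branch.

Steps most likely to fail:

**Step 8.** Hydride delivery to C4, which is flanked by a 2,6-disubstituted aryl group and the peri 5-methoxy group, may stall, may discriminate the two faces poorly, or the lactone may be reduced further. The fallback sets C4 by iminium catalysis instead, setting out from aldehyde 3 and phenol 8 and returning at lactone 11. Wittig olefination of 3 with Ph3P=CHCHO should give (E)-3-[2-(benzyloxy)-6-methoxy-4-(triisopropylsilyloxy)phenyl]prop-2-enal F1. Friedel–Crafts alkylation of F1 by the ortho carbon of phenol 8 under an α,α-diphenylprolinol trimethylsilyl ether catalyst (enantiomer chosen for 4S), followed by spontaneous hemiacetal closure, should give the (4S)-4-arylchroman-2-ol F2. Oxidation of the lactol (Ag2CO3 on celite, toluene, reflux) returns 11.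

**Step 12.** The alkoxyphosphonium ion may eliminate to the styrene, or ionise with loss of configuration at C2, and the hindered phenoxide may be slow. The fallback closes the ring at the other end of the ether with retention at the carbinol, setting out from ketone 14 and returning at flavan 16. Transfer hydrogenation with RuCl[(S,S)-TsDPEN](p-cymene) should give the (1S,3R)-alcohol F3. Triflation of the phenol alone (PhNTf2, K2CO3, THF) gives the aryl triflate F4. Intramolecular Pd-catalysed C–O coupling (Pd(OAc)2, 2-(di-tert-butylphosphino)-2',4',6'-triisopropylbiphenyl, Cs2CO3, toluene, 80 °C) then forms O1–C8a with the carbinol configuration unchanged, giving 16.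

**Step 19.** Carbometalation of the electron-rich chromone may be slow, the rhodium enolate may open the pyranone ring, or facial selectivity may be poor. The fallback closes the flavanone by oxa-Michael addition, setting out from aldehyde 19 and returning at 26. MeMgBr addition should give the 1-arylethanol F5, and Dess–Martin oxidation the acetophenone F6. Claisen–Schmidt condensation with benzaldehyde in KOH/EtOH, which also removes both silyl ethers, gives the 2'-hydroxychalcone F7. A quinine-derived bifunctional thiourea then catalyses the intramolecular oxa-Michael addition to 26; catalyst control is expected to be weaker here, but the (2S)-epimer is a diastereomer and would be removed by chromatography.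

## Further compounds

F1 | step 8 | (E)-3-[2-(benzyloxy)-6-methoxy-4-(triisopropylsilyloxy)phenyl]prop-2-enal | COc1cc(O[Si](C(C)C)(C(C)C)C(C)C)cc(OCc2ccccc2)c1/C=C/C=O
F2 | step 8 | (4S)-4-[2-(benzyloxy)-6-methoxy-4-(triisopropylsilyloxy)phenyl]-5,8-dimethoxy-7-(triisopropylsilyloxy)chroman-2-ol (anomer mixture) | COc1cc(O[Si](C(C)C)(C(C)C)C(C)C)cc(OCc2ccccc2)c1[C@@H]1CC(O)Oc2c(OC)c(O[Si](C(C)C)(C(C)C)C(C)C)cc(OC)c21
F3 | step 12 | (1S,3R)-3-[2-(benzyloxy)-6-methoxy-4-(triisopropylsilyloxy)phenyl]-3-[2-hydroxy-3,6-dimethoxy-4-(triisopropylsilyloxy)phenyl]-1-phenylpropan-1-ol | COc1cc(O[Si](C(C)C)(C(C)C)C(C)C)cc(OCc2ccccc2)c1[C@@H](c1c(OC)cc(O[Si](C(C)C)(C(C)C)C(C)C)c(OC)c1O)C[C@H](O)c1ccccc1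
F4 | step 12 | 2-{(1S,3S)-1-[2-(benzyloxy)-6-methoxy-4-(triisopropylsilyloxy)phenyl]-3-hydroxy-3-phenylpropyl}-3,6-dimethoxy-5-(triisopropylsilyloxy)phenyl trifluoromethanesulfonate | COc1cc(O[Si](C(C)C)(C(C)C)C(C)C)cc(OCc2ccccc2)c1[C@@H](c1c(OC)cc(O[Si](C(C)C)(C(C)C)C(C)C)c(OC)c1OS(=O)(=O)C(F)(F)F)C[C@H](O)c1ccccc1
F5 | step 19 | 1-{2-(benzyloxy)-3-[(2S,4S)-5,8-dimethoxy-2-phenyl-7-(triisopropylsilyloxy)chroman-4-yl]-4-methoxy-6-(triisopropylsilyloxy)phenyl}ethan-1-ol (both carbinol epimers) | COc1cc(O[Si](C(C)C)(C(C)C)C(C)C)c(C(C)O)c(OCc2ccccc2)c1[C@@H]1C[C@@H](c2ccccc2)Oc2c(OC)c(O[Si](C(C)C)(C(C)C)C(C)C)cc(OC)c21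
F6 | step 19 | 1-{2-(benzyloxy)-3-[(2S,4S)-5,8-dimethoxy-2-phenyl-7-(triisopropylsilyloxy)chroman-4-yl]-4-methoxy-6-(triisopropylsilyloxy)phenyl}ethan-1-one | COc1cc(O[Si](C(C)C)(C(C)C)C(C)C)c(C(C)=O)c(OCc2ccccc2)c1[C@@H]1C[C@@H](c2ccccc2)Oc2c(OC)c(O[Si](C(C)C)(C(C)C)C(C)C)cc(OC)c21
F7 | step 19 | (E)-1-{2-(benzyloxy)-6-hydroxy-3-[(2S,4S)-7-hydroxy-5,8-dimethoxy-2-phenylchroman-4-yl]-4-methoxyphenyl}-3-phenylprop-2-en-1-one | COc1cc(O)c(C(=O)/C=C/c2ccccc2)c(OCc2ccccc2)c1[C@@H]1C[C@@H](c2ccccc2)Oc2c(OC)c(O)cc(OC)c21
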